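The cycloheptene ring is read as a cyclohexenone plus one carbon. C5–C6(O)–C8(Me)=C9–C10–C1 is the 2-methylcyclohex-2-enone ring of (S)-carvone, and C7 is a CH2 wedged between carbonyl carbon C6 and alkene carbon C8. The cyclopentane (C1–C5) is therefore assembled on carvone, where C5 is the only enolisable ring carbon, and the ring is enlarged afterwards. In one flask LiCHBr2 adds to C6, and bromine–lithium exchange sets off a 1,2-shift of alkenyl C8. This forms C6–C7 and C7–C8, cuts C6–C8 and leaves C8=C9 unconjugated. The substrate is a cis-hydrindenone with the complete cyclopentane, protected as 2-OTBS and 4-OTES ethers.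

Key step: step 14

Remark: target numbering is used for every intermediate; α is the face of H-5 and of the C1 methyl group, β the other face; the C4 carbinol centre of 4–13 is drawn as the expected anti-aldol epimer, and its epimer converges in step 7.

Step 1
Reactants: 1 (S)-carvone; 2 isobutyraldehyde
Product: 4 aldol adduct (5β side chain trans to the 1α-isopropenyl group), via lithium dienolate 3 (not isolated)
Conditions: LiN(iPr)2, THF, −78 °C; 2, −78 °C; AcOH, −78 °C
Reagents that add atoms: none
Why: Kinetic α′-deprotonation gives the cross-conjugated dienolate, whose aldol addition through a Zimmerman–Traxler chair should place the new chain at C5 trans to the isopropenyl group (H-5 α) and give mainly the anti carbinol at C4, a centre that step 7 erases.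

Step 2
Reactants: 4 aldol adduct
Product: 5 allylic diol (6α-OH)
Conditions: NaBH4, CeCl3·7H2O, MeOH, −78 to −20 °C
Reagents that add atoms: none
Why: In this Luche 1,2-reduction hydride attacks C6 axially, as in the conversion of carvone into cis-carveol, so the 6-OH should be equatorial, α and trans to the C5 chain, and H-5, the only relay of chirality once C1 is flattened, loses its acidity.

Step 3
Reactants: 5 allylic diol
Product: 6 6α-TBS ether with free 4-OH
Conditions: TBSCl (1.05 equiv), imidazole, DMF, 0 °C
Reagents that add atoms: tert-butyldimethylsilyl chloride, CC(C)(C)[Si](C)(C)Cl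
Why: Sterically differentiated silyl ether formation should take only O6, because the allylic 6-OH has one flat sp2 neighbour whereas the 4-OH lies between two branched carbons.

Step 4
Reactants: 6 6α-TBS ether
Product: 8 methyl ketone (1α-acetyl), via vicinal diol 7 (not isolated)
Conditions: OsO4 (cat.), NaIO4, 2,6-lutidine, dioxane–H2O, rt
Reagents that add atoms: osmium tetroxide, O=[Os](=O)(=O)=O; sodium periodate, [Na+].[O-]I(=O)(=O)=O
Why: In this Lemieux–Johnson cleavage OsO4 prefers the open 1,1-disubstituted alkene to the trisubstituted C8=C9 flanked by CH3 and OTBS, and periodate cuts the diol to the C2 carbonyl with C3 as its methyl group.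

Step 5
Reactants: 8 methyl ketone
Product: 9 bis-TMS compound (C1=C2 enol ether plus 4-OTMS)
Conditions: TMSCl, NaI, Et3N, MeCN, rt
Reagents that add atoms: chlorotrimethylsilane, C[Si](C)(C)Cl
Why: Equilibrating silyl enol ether formation with iodotrimethylsilane made in the flask favours the tetrasubstituted C1=C2 isomer, the same preference that hindered 20-oxo steroids show for their 17(20)-enol derivatives, and it caps O4 in the same operation.

Step 6
Reactants: 9 bis-TMS compound; 10 iodomethane
Product: 13 γ-hydroxy ketone (1α-CH3 and 1β-acetyl), via lithium enolate 11 (not isolated), via 4-OTMS ketone 12 (not isolated)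
Conditions: MeLi, THF, 0 °C to rt; 10, DMPU, −78 to 0 °C; 1 M HCl, THF, 0 °C
Reagents that add atoms: none
Why: MeLi releases the enolate regiospecifically from the silyl enol ether, allylic 1,3-strain with the enolate substituents forces the C5 chain axial on the β face, and C-methylation should therefore occur trans-diaxially from the α face to make C1 quaternary with CH3 cis to H-5, after which dilute acid frees O4.

Step 7
Reactants: 13 γ-hydroxy ketone
Product: 14 1,4-diketone (C2 and C4 carbonyls)
Conditions: Dess–Martin periodinane, CH2Cl2, 0 °C to rt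
Reagents that add atoms: none
Why: Dess–Martin oxidation converts the only free alcohol into the isopropyl ketone under non-basic conditions that leave H-5 in place.

Step 8
Reactants: 14 1,4-diketone
Product: 16 cis-hydrindene hydroxy ketone (4β-OH and 4α-isopropyl), via lithium enolate 15 (not isolated)
Conditions: LiN(SiMe3)2, THF, −78 to −40 °C; AcOH, −78 °C
Reagents that add atoms: none
Why: In this intramolecular aldol addition (5-enolexo-exo-trig) the amide base takes a proton from the unhindered C3 methyl group, and C3 adds to the C4 carbonyl in the rotamer that turns the isopropyl group outward beside H-5, which should leave 4-OH β, next to C6, and the ring fusion cis.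

Step 9
Reactants: 16 cis-hydrindene hydroxy ketone
Product: 17 2β,4β-diol
Conditions: NaBH4, CeCl3·7H2O, MeOH, −40 to 0 °C
Reagents that add atoms: none
Why: In this substrate-controlled borohydride reduction under nearly neutral Luche conditions the cyclohexene ring (C6 and C10) roofs the β face of the cyclopentanone, so hydride should enter from the convex α face and give the 2β-alcohol, trans to the C1 methyl group and cis to 4-OH.

Step 10
Reactants: 17 2β,4β-diol
Product: 18 2β,4β,6α-triol
Conditions: Bu4NF, THF, rt
Reagents that add atoms: none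
Why: Fluoride-induced desilylation removes the only silyl group present, so no selectivity is required.

Step 11
Reactants: 18 triol
Product: 19 enone diol
Conditions: MnO2, CH2Cl2, rt
Reagents that add atoms: none
Why: Allylic oxidation with MnO2 touches only the 6-OH, so the 2-methylcyclohexenone returns while the saturated 2-OH and the tertiary 4-OH remain.

Step 12
Reactants: 19 enone diol
Product: 20 2β-TBS ether with free 4-OH
Conditions: TBSOTf (1.2 equiv), 2,6-lutidine, CH2Cl2, −78 to −30 °C
Reagents that add atoms: tert-butyldimethylsilyl triflate, CC(C)(C)[Si](C)(C)OS(=O)(=O)C(F)(F)F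
Why: Silyl triflate protection at low temperature distinguishes the secondary 2-OH from the tertiary 4-OH buried beside the isopropyl group.

Step 13
Reactants: 20 2β-TBS ether
Product: 21 cis-hydrindenone (2β-OTBS and 4β-OTES)
Conditions: TESOTf, 2,6-lutidine, CH2Cl2, 0 °C
Reagents that add atoms: triethylsilyl triflate, CC[Si](CC)(CC)OS(=O)(=O)C(F)(F)F
Why: Silylation with the smaller TESOTf caps the hindered tertiary alcohol, which blocks retro-aldol cleavage of C4–C5 in the basic key step and can later be removed beside TBS.

Step 14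
Reactants: 21 cis-hydrindenone; 22 dibromomethane
Product: 27 hydroazulen-6-one with C8=C9, via dibromomethyllithium 23 (not isolated), via lithium carbinolate 24 (not isolated), via β-oxido carbenoid 25 (not isolated), via lithium dienolate 26 (not isolated)
Conditions: lithium 2,2,6,6-tetramethylpiperidide, THF, −78 °C; n-BuLi, −78 to −20 °C; AcOH, THF, −78 °C
Reagents that add atoms: none
Why: The amide base deprotonates 22 to 23, which adds 1,2 to the C6 carbonyl; n-BuLi then exchanges one bromine of 24, and in carbenoid 25 the C6–C8 σ-bond shifts to the carbenoid carbon as bromide leaves, which forms C7–C8 beside the C6–C7 bond made in the addition and delivers dienolate 26. The closest known reaction type is the dibromomethyllithium (β-oxido carbenoid) one-carbon homologation of cyclic ketones and cyclohexenones, a relative of the Tiffeneau–Demjanov rearrangement. The cycloheptene ring is closed by ring enlargement, a 1,2-migration inside the six-membered ring, so no chain ends have to meet and no medium-ring cyclisation penalty arises. No stereocentre is made: C6 returns to sp2, so the face of addition is irrelevant, and C1, C2, C4 and C5 are spectators because the enolate is generated toward C7 and never toward C5. The step needs addition before enolisation, migration of sp2 C8 rather than sp3 C5, and α-protonation: H-5 is buried between the quaternary carbons C1 and C4; the alkenyl group migrates with π-participation, whereas C5 is inductively deactivated by O4 and too crowded to align anti to the C–Br bond; and a cold AcOH quench should protonate the extended enolate kinetically at C7, which keeps C8=C9 where the target has it. Lithium as counter-ion and the low temperature keep the TES group on O4 and so suppress both retro-aldol cleavage and silyl transfer to O6.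

Step 15
Reactants: 27 hydroazulen-6-one
Product: 28 4β-hydroxy ketone
Conditions: HF·pyridine, pyridine, THF, 0 °C
Reagents that add atoms: none
Why: Selective desilylation with buffered HF·pyridine cleaves TES much faster than the neopentyl TBS ether, and the weakly acidic medium should neither move C8=C9 into conjugation nor dehydrate C4.

Step 16
Reactants: 28 4β-hydroxy ketone
Product: 29 4β,6α-diol
Conditions: Me4NBH(OAc)3, MeCN–AcOH, −30 °C
Reagents that add atoms: none
Why: In this Evans–Saksena reduction ligand exchange binds boron to the 4β-OH and hydride is delivered within the chelate to the β face of C6, so the 6α-alcohol, 1,3-anti to 4-OH, should result.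

Step 17
Reactants: 29 4β,6α-diol; 30 3,4,5-trimethoxybenzoyl chloride
Product: 31 6α-(3,4,5-trimethoxybenzoate)
Conditions: Et3N, DMAP (cat.), CH2Cl2, rt
Reagents that add atoms: none
Why: DMAP-catalysed acylation takes the only free secondary alcohol, since the tertiary 4-OH is inert under these conditions, as it is in related daucane 4,6-diols.

Step 18
Reactants: 31 6α-ester
Product: 32 2β,4β-diol 6-ester
Conditions: HF·pyridine, THF, rt
Reagents that add atoms: none
Why: Fluoride-mediated desilylation removes the last silyl ether, and the acidic fluoride source avoids the alkoxide that could trigger acyl migration or ester cleavage.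

Step 19
Reactants: 32 2β,4β-diol 6-ester; 33 angelic acid
Product: 35 target CNP0112256.1, via mixed anhydride 34 (not isolated)
Conditions: 33, 2,4,6-trichlorobenzoyl chloride, Et3N, toluene, rt; 32, 80 °C
Reagents that add atoms: none
Why: In this Yamaguchi-type mixed-anhydride esterification run without nucleophilic catalyst the secondary 2-OH attacks the unhindered angeloyl carbonyl, no addition–elimination path to the tiglate is opened so the Z geometry should be retained, and the tertiary 4-OH does not react.

Compound list
1 | (S)-(+)-carvone | CC1=CC[C@H](C(C)=C)CC1=O | starting material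
2 | isobutyraldehyde | CC(C)C=O | starting material
3 | lithium cross-conjugated dienolate of carvone (C5=C6–OLi) | CC1=CC[C@H](C(C)=C)C=C1O[Li] | intermediate
4 | aldol adduct: carvone with a 5β-(1-hydroxy-2-methylpropyl) chain, H-5 α, isopropenyl 1α, anti carbinol | CC(C)[C@H](O)[C@H]1C(=O)C(C)=CC[C@@H]1C(C)=C | intermediate
5 | allylic diol, 6α-OH trans to the C5 chain | CC(C)[C@H](O)[C@H]1[C@H](O)C(C)=CC[C@@H]1C(C)=C | intermediate
6 | 6α-TBS ether with free 4-OH | CC(C)[C@H](O)[C@H]1[C@H](O[Si](C)(C)C(C)(C)C)C(C)=CC[C@@H]1C(C)=C | intermediate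
7 | vicinal diol from the isopropenyl group (new carbinol centre not defined) | CC(C)[C@H](O)[C@H]1[C@H](O[Si](C)(C)C(C)(C)C)C(C)=CC[C@@H]1C(C)(O)CO | intermediate
8 | methyl ketone, 1α-acetyl, free 4-OH | CC(C)[C@H](O)[C@H]1[C@H](O[Si](C)(C)C(C)(C)C)C(C)=CC[C@@H]1C(C)=O | intermediate
9 | tetrasubstituted C1=C2 TMS enol ether with 4-OTMS (alkene geometry not defined, inconsequential) | CC(C)[C@H](O[Si](C)(C)C)[C@H]1[C@H](O[Si](C)(C)C(C)(C)C)C(C)=CCC1=C(C)O[Si](C)(C)C | intermediate
10 | iodomethane | CI | starting material
11 | lithium enolate C1=C2–OLi | CC(C)[C@H](O[Si](C)(C)C)[C@H]1[C@H](O[Si](C)(C)C(C)(C)C)C(C)=CCC1=C(C)O[Li] | intermediate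
12 | methylated ketone still carrying 4-OTMS | CC(C)[C@H](O[Si](C)(C)C)[C@H]1[C@H](O[Si](C)(C)C(C)(C)C)C(C)=CC[C@@]1(C)C(C)=O | intermediate
13 | γ-hydroxy ketone, quaternary C1 with 1α-CH3 and 1β-acetyl | CC(C)[C@H](O)[C@H]1[C@H](O[Si](C)(C)C(C)(C)C)C(C)=CC[C@@]1(C)C(C)=O | intermediate
14 | 1,4-diketone, 5β-isobutyryl cis to 1β-acetyl | CC(C)C(=O)[C@H]1[C@H](O[Si](C)(C)C(C)(C)C)C(C)=CC[C@@]1(C)C(C)=O | intermediate
15 | lithium enolate C2(OLi)=C3H2 | CC(C)C(=O)[C@H]1[C@H](O[Si](C)(C)C(C)(C)C)C(C)=CC[C@@]1(C)C(=C)O[Li] | intermediate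
16 | cis-hydrindene hydroxy ketone: 2-oxo, 4β-OH, 4α-isopropyl, 6α-OTBS | O=C1C[C@](O)(C(C)C)[C@H]2[C@H](O[Si](C)(C)C(C)(C)C)C(C)=CC[C@@]12C | intermediate
17 | 2β,4β-diol, 6α-OTBS | O[C@H]1C[C@](O)(C(C)C)[C@H]2[C@H](O[Si](C)(C)C(C)(C)C)C(C)=CC[C@@]12C | intermediate
18 | 2β,4β,6α-triol | O[C@H]1C[C@](O)(C(C)C)[C@H]2[C@H](O)C(C)=CC[C@@]12C | intermediate
19 | enone diol (6-oxo, C8=C9) | O[C@H]1C[C@](O)(C(C)C)[C@H]2C(=O)C(C)=CC[C@@]12C | intermediate
20 | 2β-TBS ether of the enone diol | CC(C)(C)[Si](C)(C)O[C@H]1C[C@](O)(C(C)C)[C@H]2C(=O)C(C)=CC[C@@]12C | intermediate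
21 | cis-hydrindenone, 2β-OTBS, 4β-OTES | CC(C)(C)[Si](C)(C)O[C@H]1C[C@](O[Si](CC)(CC)CC)(C(C)C)[C@H]2C(=O)C(C)=CC[C@@]12C | intermediate
22 | dibromomethane | BrCBr | starting material
23 | dibromomethyllithium | [Li]C(Br)Br | intermediate
24 | lithium dibromomethyl carbinolate (C6 configuration not defined, erased in the same step) | CC(C)(C)[Si](C)(C)O[C@H]1C[C@](O[Si](CC)(CC)CC)(C(C)C)[C@H]2C(O[Li])(C(Br)Br)C(C)=CC[C@@]12C | intermediate
25 | β-oxido carbenoid | CC(C)(C)[Si](C)(C)O[C@H]1C[C@](O[Si](CC)(CC)CC)(C(C)C)[C@H]2C(O[Li])(C([Li])Br)C(C)=CC[C@@]12C | intermediate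
26 | lithium dienolate C6(OLi)=C7–C8(Me)=C9 | CC(C)(C)[Si](C)(C)O[C@H]1C[C@](O[Si](CC)(CC)CC)(C(C)C)[C@H]2C(O[Li])=CC(C)=CC[C@@]12C | intermediate
27 | hydroazulen-6-one with C8=C9, 2β-OTBS, 4β-OTES | CC(C)(C)[Si](C)(C)O[C@H]1C[C@](O[Si](CC)(CC)CC)(C(C)C)[C@H]2C(=O)CC(C)=CC[C@@]12C | intermediate
28 | 4β-hydroxy hydroazulen-6-one | CC(C)(C)[Si](C)(C)O[C@H]1C[C@](O)(C(C)C)[C@H]2C(=O)CC(C)=CC[C@@]12C | intermediate
29 | 4β,6α-diol, 2β-OTBS | CC(C)(C)[Si](C)(C)O[C@H]1C[C@](O)(C(C)C)[C@H]2[C@H](O)CC(C)=CC[C@@]12C | intermediate
30 | 3,4,5-trimethoxybenzoyl chloride | COc1cc(cc(OC)c1OC)C(=O)Cl | starting material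
31 | 6α-(3,4,5-trimethoxybenzoate), 2β-OTBS | CC(C)(C)[Si](C)(C)O[C@H]1C[C@](O)(C(C)C)[C@H]2[C@H](OC(=O)c3cc(OC)c(OC)c(OC)c3)CC(C)=CC[C@@]12C | intermediate
32 | 2β,4β-diol 6α-(3,4,5-trimethoxybenzoate) | O[C@H]1C[C@](O)(C(C)C)[C@H]2[C@H](OC(=O)c3cc(OC)c(OC)c(OC)c3)CC(C)=CC[C@@]12C | intermediate
33 | angelic acid, (Z)-2-methylbut-2-enoic acid | C/C=C(/C)C(=O)O | starting material
34 | angelic 2,4,6-trichlorobenzoic anhydride | C/C=C(/C)C(=O)OC(=O)c1c(Cl)cc(Cl)cc1Cl | intermediate
35 | CNP0112256.1 | C/C=C(/C)C(=O)O[C@H]1C[C@](O)(C(C)C)[C@H]2[C@H](OC(=O)c3cc(OC)c(OC)c(OC)c3)CC(C)=CC[C@@]12C | target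

Total step count: 19. Longest linear sequence: 19 steps (1 to 35).

Steps most likely to fail

1. Step 14. Addition to the crowded C6 carbonyl may be slow. H-5 may be removed instead, with loss of the 4-silyloxy group. C5 may also migrate in place of C8, which would insert the CH2 on the wrong side. The fallback inserts the carbon through a cyclopropanol, where an enol ether fixes the regiochemistry. Setting out from 21, conjugate reduction with LiBH(s-Bu)3 and trapping with TMSCl would give the C6=C8 silyl enol ether F1. Et2Zn/CH2I2 would then give the siloxycyclopropane F2. FeCl3 in DMF would open it to the β-chloro ketone F3, and NaOAc in MeOH would give the conjugated cycloheptenone F4. KOtBu in THF would convert F4 into the potassium dienolate F5, and a cold AcOH quench protonates it at C7, which comes back to the route at 27.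

2. Step 6 (fed by step 5). Incomplete equilibration would leave terminal enol ether and lead to methylation at C3. Proton transfer between product and enolate would cause over-alkylation. The pseudoaxial 6-OTBS group could also erode the facial bias. The fallback methylates C1 as a lactone enolate, which has a single α-position and a face dictated by the bicycle. Setting out from 8, LiN(iPr)2/TMSCl would give the kinetic terminal enol ether F6. One equivalent of ozone, then Me2S and an acidic work-up, would give the hydroxy acid F7, and PPTS in warm benzene would close it to the γ-lactone F8. LiN(iPr)2 and 10 would give the cis-fused 1α-methyl lactone F9. One equivalent of MeLi at −78 °C would open F9 to the methyl ketone, rejoining the route at 13.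

3. Step 9. Facial selectivity may be poor if the 1α-methyl and 4α-isopropyl groups hinder the convex face as much as the cyclohexene ring hinders the concave one. The fallback sets the opposite configuration on purpose and then inverts it. Setting out from 16, Me4NBH(OAc)3 bound to the 4β-OH would deliver hydride to the β face and give the 2α-alcohol F10. A Mitsunobu reaction (PPh3, DIAD, 4-nitrobenzoic acid), known for neopentyl cyclopentanols such as 17-hydroxy steroids, would invert C2 to the 2β-(4-nitrobenzoate) F11. K2CO3 in MeOH would then release the diol, coming back at 17.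

Further compounds
F1 | step 14 | C6=C8 trimethylsilyl enol ether | CC(C)(C)[Si](C)(C)O[C@H]1C[C@](O[Si](CC)(CC)CC)(C(C)C)[C@H]2C(O[Si](C)(C)C)=C(C)CC[C@@]12C
F2 | step 14 | siloxycyclopropane (C6–C7–C8 ring, face not defined) | CC(C)(C)[Si](C)(C)O[C@H]1C[C@](O[Si](CC)(CC)CC)(C(C)C)[C@H]2C3(O[Si](C)(C)C)CC3(C)CC[C@@]12C
F3 | step 14 | 8-chloro hydroazulen-6-one (C8 not defined) | CC(C)(C)[Si](C)(C)O[C@H]1C[C@](O[Si](CC)(CC)CC)(C(C)C)[C@H]2C(=O)CC(C)(Cl)CC[C@@]12C
F4 | step 14 | conjugated hydroazulen-6-one with C7=C8 | CC(C)(C)[Si](C)(C)O[C@H]1C[C@](O[Si](CC)(CC)CC)(C(C)C)[C@H]2C(=O)C=C(C)CC[C@@]12C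
F5 | step 14 | potassium dienolate C6(OK)=C7–C8(Me)=C9 | CC(C)(C)[Si](C)(C)O[C@H]1C[C@](O[Si](CC)(CC)CC)(C(C)C)[C@H]2C(O[K])=CC(C)=CC[C@@]12C
F6 | step 6 | terminal C2=C3 trimethylsilyl enol ether with 4-OTMS | CC(C)[C@H](O[Si](C)(C)C)[C@H]1[C@H](O[Si](C)(C)C(C)(C)C)C(C)=CC[C@@H]1C(=C)O[Si](C)(C)C
F7 | step 6 | hydroxy acid (C2 as carboxyl group) | CC(C)[C@H](O)[C@H]1[C@H](O[Si](C)(C)C(C)(C)C)C(C)=CC[C@@H]1C(=O)O
F8 | step 6 | γ-lactone O4–C2(=O) | CC(C)[C@H]3[C@H]1[C@H](O[Si](C)(C)C(C)(C)C)C(C)=CC[C@@H]1C(=O)O3
F9 | step 6 | cis-fused 1α-methyl γ-lactone | CC(C)[C@H]3[C@H]1[C@H](O[Si](C)(C)C(C)(C)C)C(C)=CC[C@@]1(C)C(=O)O3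
F10 | step 9 | 2α,4β-diol (2-epimer of 17) | O[C@@H]1C[C@](O)(C(C)C)[C@H]2[C@H](O[Si](C)(C)C(C)(C)C)C(C)=CC[C@@]12C
F11 | step 9 | 2β-(4-nitrobenzoate) | O=C(O[C@H]1C[C@](O)(C(C)C)[C@H]2[C@H](O[Si](C)(C)C(C)(C)C)C(C)=CC[C@@]12C)c1ccc(cc1)[N+](=O)[O-]
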